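The constants were set for the occasion; the result is computed.

substrate 0.10 M; partner 0.105 M; time 20 s
    substrate → intermediate (k1 = 0.072 s⁻¹)
    partner + intermediate → target (k2 = 4.4 L mol⁻¹ s⁻¹)
    crystals ⇌ target, rate k3*(cs3 - [target]) while solid is left; crystals form when [target] > cs3 (cs3 = 0.096 M, k3 = 6.6 s⁻¹)
    partner + target ⇌ idle adduct, settled at all times (K4 = 3.5 L mol⁻¹)
- target and crystals and idle adduct together at 20 s, in percent of the substrate charged
- concentration of target in solution at 20 s, in percent of saturation
- target is meant together with its crystals and idle adduct
- solid, in amounts per volume of the solution: crystals
- run time (flask): 20 s

Begin with what is slow. In the flask substrate needs 9.6 s to halve and intermediate 1.5 s with partner as charged, so substrate is slower, but partner falls. By 20 s the first step has turned over 76.3 % of the substrate. Replace the falling c(partner) by its mean, the charge less half of what turned over: 0.0668 M. The second step then is pseudo-first-order. Multiply its constant by that mean and divide by the constant of the first step: 4.09. This clearance ratio, the lifetime of a substrate molecule over that of an intermediate molecule with partner held at its mean, compares rate constants, not the two rates, and it reads the outcome: in this picture intermediate stands at the substrate left divided by the ratio less one, 7.68 % of the charge, and the total target is 68.6 %.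

Now test whether one number was enough. That total leaves c(partner) at 0.0364 M, and there the ratio is 2.22, which gives 56.9 %. So the mean replaces a curve at a real price. I commit to the middle, 62.8 %. Even the upper total stays below the solubility, so no crystals form, and with the idle adduct at balance the dissolved target is 58.0 % of saturation.

The forecast gives 64 % and 60 %, both slightly above mine, on the ground that “the second step slows as partner is used up”.

The flask gives 64.0 % and 59.5 %, with 12.3 % intermediate and 0 % crystals. Carry the ratio to the neighbour charged with 0.026 M of partner. Its substrate turns over more than that charge can meet, so the mean is half the charge, and the ratio is 0.794, below one: it reads an intermediate molecule as outliving a substrate molecule. That neighbour holds 52.0 % intermediate against 24.3 % target, with 5.92 % of its partner left.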